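**Strategy.** The route is cut at the pyran bond O1–C2 together with the exocyclic bond C1'–C2'. An enantioselective Pd(II)-catalysed domino oxypalladation/carbonylation of an achiral o-(3-methylbut-3-enyl)phenol closes the dihydropyran ring, sets the quaternary stereocentre C2 under ligand control and appends C2' as an ester in one operation. It exploits the fact that C2 of the chroman carries O1, a methyl group, C3 and C1' but no hydrogen: the C1'–Pd intermediate cannot β-eliminate and is forced to capture CO. The precursor comes from trimethylhydroquinone in four steps. C4' and C8' are bought, the C12'=C13' alkene is made by allylic transposition, and the halves are joined at C2'–C3'.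

Key step: step 5

Remark: CIP descriptors change along the route without any change in spatial arrangement ((2S) in 9–13 becomes (2R) in 24 and 25; the 8' centre of the target is S only because the C12'=C13' double bond outranks the C4' branch), so the SMILES strings are decisive.
Remark: the sense of induction of (S,S)-Bn-BOXAX in step 5 is assumed by analogy with related 2-methyl-2-substituted chromans; should it prove opposite, the (R,R)-ligand is used.
Remark: compounds 1, 2, 14 and 16 are taken as commercial; (S,S)-Bn-BOXAX, (aS)-2,2'-bis[(4S)-4-benzyl-4,5-dihydrooxazol-2-yl]-1,1'-binaphthyl, is a known ligand prepared separately and treated as a catalyst component.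

Step 1
Reactants: 1 2,3,5-trimethylhydroquinone; 2 methyl vinyl ketone
Product: 4 rac-2-methoxy-2,5,7,8-tetramethylchroman-6-ol, via hemiketal 3 (not isolated)
Conditions: HC(OMe)3, MeOH, H2SO4 (cat.), 0 °C → rt
Reagents that add atoms: trimethyl orthoformate, COC(OC)OC
Why: acid-catalysed conjugate C-alkylation (Friedel–Crafts-type Michael addition) at the only free ring position, ring closure to the hemiketal and orthoformate-driven ketalisation should tie O1 into a ring and leave only the O6 phenol free; the ketal centre is racemic and is erased in step 4.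

Step 2
Reactants: 4 rac-2-methoxy-2,5,7,8-tetramethylchroman-6-ol
Product: 5 rac-6-(benzyloxy)-2-methoxy-2,5,7,8-tetramethylchromane
Conditions: BnBr, K2CO3, DMF, 60 °C
Reagents that add atoms: benzyl bromide, BrCc1ccccc1
Why: Williamson etherification of the hindered phenoxide should proceed cleanly because the mixed ketal is stable to base.

Step 3
Reactants: 5 rac-6-(benzyloxy)-2-methoxy-2,5,7,8-tetramethylchromane
Product: 6 rac-6-(benzyloxy)-2,5,7,8-tetramethylchroman-2-ol
Conditions: 1 M HCl, acetone, rt
Reagents that add atoms: water, O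
Why: acid hydrolysis of the mixed ketal through the aryloxy-stabilised oxocarbenium ion should give the hemiketal under conditions that do not touch the benzyl aryl ether.

Step 4
Reactants: 6 rac-6-(benzyloxy)-2,5,7,8-tetramethylchroman-2-ol
Product: 8 4-(benzyloxy)-2,3,5-trimethyl-6-(3-methylbut-3-en-1-yl)phenol, via open-chain ketone 7 (not isolated)
Conditions: Ph3PCH3Br (3 equiv), KOtBu (3 equiv), THF, 0 → 60 °C; aq. NH4Cl
Reagents that add atoms: methyltriphenylphosphonium bromide (as its ylide), C[P+](c1ccccc1)(c1ccccc1)c1ccccc1.[Br-]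
Why: Wittig methylenation should work as on a lactol, since base opens the hemiketal to the phenoxide of methyl ketone 7, which the excess ylide converts into the 1,1-disubstituted alkene.

Step 5
Reactants: 8 4-(benzyloxy)-2,3,5-trimethyl-6-(3-methylbut-3-en-1-yl)phenol
Product: 11 methyl 2-[(2S)-6-(benzyloxy)-2,5,7,8-tetramethylchroman-2-yl]acetate, via alkylpalladium(II) trifluoroacetate 9 (not isolated), via acylpalladium(II) trifluoroacetate 10 (not isolated)
Conditions: Pd(OCOCF3)2 (5 mol %), (S,S)-Bn-BOXAX (20 mol %), p-benzoquinone (4 equiv), CO (1 atm), MeOH, rt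
Reagents that add atoms: carbon monoxide, [C-]#[O+]; methanol, CO
Why: The Pd(II)–bis(oxazoline) complex binds the 1,1-disubstituted alkene and the phenol of 8, O1 adds to the internal alkene carbon (intramolecular oxypalladation), and the σ-alkylpalladium species 9, which has no β-hydrogen because C2 is fully substituted, inserts CO to give acyl complex 10, which methanol cleaves to ester 11 while p-benzoquinone reoxidises Pd(0) to Pd(II). The closest known reaction type is the enantioselective domino Wacker-type cyclisation/carbonylation/methoxylation of o-homoallylic phenols to 2,2-disubstituted chromans under Pd(II)/BOXAX catalysis. The dihydropyran ring closes in the 6-exo-trig mode. The single new stereocentre C2 is set by the C2-symmetric ligand, which differentiates the enantiotopic alkene faces of the achiral substrate in the oxypalladation (pure catalyst control), and (S,S)-Bn-BOXAX is expected to give the (2S)-ester. The step needs high enantioface selectivity and chemoselectivity for cyclisation and CO capture over oxidation of the electron-rich arene and over acid-catalysed hydroalkoxylation to a 2,2-dimethylchroman. The benzyl cap on O6 prevents oxidation to the quinone, the fully substituted benzene ring offers no C–H site for palladation, the excess of ligand over palladium suppresses a ligand-free racemic pathway and the near-neutral medium disfavours the Brønsted-acid pathway.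

Step 6
Reactants: 11 methyl 2-[(2S)-6-(benzyloxy)-2,5,7,8-tetramethylchroman-2-yl]acetate
Product: 12 2-[(2S)-6-(benzyloxy)-2,5,7,8-tetramethylchroman-2-yl]ethan-1-ol
Conditions: LiAlH4, THF, 0 °C → rt; aq. work-up
Reagents that add atoms: none
Why: hydride reduction of the ester to the primary alcohol should leave the benzyl ether, the chroman ring and the quaternary stereocentre untouched.

Step 7
Reactants: 12 2-[(2S)-6-(benzyloxy)-2,5,7,8-tetramethylchroman-2-yl]ethan-1-ol
Product: 13 (2S)-6-(benzyloxy)-2-(2-bromoethyl)-2,5,7,8-tetramethylchromane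
Conditions: CBr4, PPh3, CH2Cl2, 0 °C
Reagents that add atoms: carbon tetrabromide, BrC(Br)(Br)Br
Why: Appel bromination of the unhindered primary alcohol runs under neutral conditions, so the aryl benzyl ether and the stereocentre two carbons away should be unaffected.

Step 8
Reactants: 14 (2S)-3-bromo-2-methylpropan-1-ol
Product: 15 [(2S)-3-bromo-2-methylpropoxy](tert-butyl)dimethylsilane
Conditions: TBSCl, imidazole, CH2Cl2, 0 °C → rt
Reagents that add atoms: tert-butyldimethylsilyl chloride, CC(C)(C)[Si](C)(C)Cl
Why: standard imidazole-mediated silylation of the primary alcohol masks the hydroxyl for Grignard formation without involving the stereocentre.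

Step 9
Reactants: 15 [(2S)-3-bromo-2-methylpropoxy](tert-butyl)dimethylsilane; 16 (R)-citronellyl bromide
Product: 18 tert-butyl(dimethyl){[(2R,6S)-2,6,10-trimethylundec-9-en-1-yl]oxy}silane, via Grignard reagent 17 (not isolated)
Conditions: Mg, THF, 40 °C; then 16, Li2CuCl4 (3 mol %), THF, −78 °C → rt
Reagents that add atoms: none
Why: Kochi-type copper-catalysed sp3–sp3 coupling of a primary alkylmagnesium bromide with a primary alkyl bromide should form C5'–C6', and both stereocentres (bought with 14 and 16) lie off the reacting carbons and are carried over unchanged.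

Step 10
Reactants: 18 tert-butyl(dimethyl){[(2R,6S)-2,6,10-trimethylundec-9-en-1-yl]oxy}silane
Product: 19 tert-butyl{[(2R,6S,9RS)-9-chloro-2,6,10-trimethylundec-10-en-1-yl]oxy}dimethylsilane
Conditions: NCS, PhSeCl (10 mol %), CH2Cl2, rt
Reagents that add atoms: N-chlorosuccinimide, O=C1CCC(=O)N1Cl
Why: selenium-catalysed ene-type allylic chlorination of the trisubstituted alkene should move the double bond into the isopropenyl position and place chlorine on the adjacent secondary carbon; the new C9 centre forms unselectively and is removed in step 11.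

Step 11
Reactants: 19 tert-butyl{[(2R,6S,9RS)-9-chloro-2,6,10-trimethylundec-10-en-1-yl]oxy}dimethylsilane
Product: 20 tert-butyl(dimethyl){[(2R,6S)-2,6,10-trimethylundec-10-en-1-yl]oxy}silane
Conditions: Pd(OAc)2 (5 mol %), n-Bu3P (20 mol %), HCO2NH4, 1,4-dioxane, 100 °C
Reagents that add atoms: none
Why: palladium-catalysed formate hydrogenolysis of the allylic chloride (Tsuji–Trost-type π-allyl chemistry) should deliver hydride to the more substituted allyl terminus, giving the 1,1-disubstituted terminal alkene and erasing the C9 centre.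

Step 12
Reactants: 20 tert-butyl(dimethyl){[(2R,6S)-2,6,10-trimethylundec-10-en-1-yl]oxy}silane
Product: 21 (2R,6S)-2,6,10-trimethylundec-10-en-1-ol
Conditions: TBAF, THF, rt
Reagents that add atoms: none
Why: fluoride-induced desilylation should free the primary alcohol without affecting the alkene or the stereocentres.

Step 13
Reactants: 21 (2R,6S)-2,6,10-trimethylundec-10-en-1-ol
Product: 22 (6S,10R)-11-bromo-2,6,10-trimethylundec-1-ene
Conditions: CBr4, PPh3, CH2Cl2, 0 °C
Reagents that add atoms: carbon tetrabromide, BrC(Br)(Br)Br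
Why: Appel bromination is an SN2 displacement at CH2, so the adjacent stereocentre should stay intact, and the 1,1-disubstituted alkene is inert to the reagent.

Step 14
Reactants: 22 (6S,10R)-11-bromo-2,6,10-trimethylundec-1-ene; 13 (2S)-6-(benzyloxy)-2-(2-bromoethyl)-2,5,7,8-tetramethylchromane
Product: 24 (2R)-6-(benzyloxy)-2,5,7,8-tetramethyl-2-[(4R,8S)-4,8,12-trimethyltridec-12-en-1-yl]chromane, via Grignard reagent 23 (not isolated)
Conditions: Mg, THF, 40 °C; then 13, Li2CuCl4 (5 mol %), THF/NMP, 0 °C → rt
Reagents that add atoms: none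
Why: Kochi-type copper-catalysed sp3–sp3 coupling of the primary Grignard reagent with the primary bromide should form C2'–C3' without touching any of the three stereocentres.

Step 15
Reactants: 24 (2R)-6-(benzyloxy)-2,5,7,8-tetramethyl-2-[(4R,8S)-4,8,12-trimethyltridec-12-en-1-yl]chromane
Product: 25 (2R)-2,5,7,8-tetramethyl-2-[(4R,8S)-4,8,12-trimethyltridec-12-en-1-yl]chroman-6-ol (CNP0115007.1)
Conditions: Na (4 equiv), NH3(l)/THF, −78 °C; then NH4Cl
Reagents that add atoms: none
Why: dissolving-metal (Birch-type) cleavage of the aryl benzyl ether by electron transfer to the benzyl group should release the phenol, while the isolated 1,1-disubstituted alkene and the electron-rich chroman are not reduced at −78 °C and no stereocentre is affected.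

**Compound list**

1 | 2,3,5-trimethylbenzene-1,4-diol (trimethylhydroquinone) | Cc1cc(O)c(C)c(C)c1O | starting material
2 | but-3-en-2-one (methyl vinyl ketone) | CC(=O)C=C | starting material
3 | rac-2,5,7,8-tetramethylchromane-2,6-diol (cyclic hemiketal of the Michael adduct) | CC1(O)CCc2c(C)c(O)c(C)c(C)c2O1 | intermediate
4 | rac-2-methoxy-2,5,7,8-tetramethylchroman-6-ol | COC1(C)CCc2c(C)c(O)c(C)c(C)c2O1 | intermediate
5 | rac-6-(benzyloxy)-2-methoxy-2,5,7,8-tetramethylchromane | COC1(C)CCc2c(C)c(OCc3ccccc3)c(C)c(C)c2O1 | intermediate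
6 | rac-6-(benzyloxy)-2,5,7,8-tetramethylchroman-2-ol (hemiketal, ring-chain tautomer of 7) | CC1(O)CCc2c(C)c(OCc3ccccc3)c(C)c(C)c2O1 | intermediate
7 | 4-[5-(benzyloxy)-2-hydroxy-3,4,6-trimethylphenyl]butan-2-one | CC(=O)CCc1c(C)c(OCc2ccccc2)c(C)c(C)c1O | intermediate
8 | 4-(benzyloxy)-2,3,5-trimethyl-6-(3-methylbut-3-en-1-yl)phenol | C=C(C)CCc1c(C)c(OCc2ccccc2)c(C)c(C)c1O | intermediate
9 | {[(2S)-6-(benzyloxy)-2,5,7,8-tetramethylchroman-2-yl]methyl}palladium(II) trifluoroacetate (BOXAX ligand omitted) | FC(F)(F)C(=O)O[Pd]C[C@]1(C)CCc2c(C)c(OCc3ccccc3)c(C)c(C)c2O1 | intermediate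
10 | {[(2S)-6-(benzyloxy)-2,5,7,8-tetramethylchroman-2-yl]acetyl}palladium(II) trifluoroacetate (BOXAX ligand omitted) | FC(F)(F)C(=O)O[Pd]C(=O)C[C@]1(C)CCc2c(C)c(OCc3ccccc3)c(C)c(C)c2O1 | intermediate
11 | methyl 2-[(2S)-6-(benzyloxy)-2,5,7,8-tetramethylchroman-2-yl]acetate | COC(=O)C[C@]1(C)CCc2c(C)c(OCc3ccccc3)c(C)c(C)c2O1 | intermediate
12 | 2-[(2S)-6-(benzyloxy)-2,5,7,8-tetramethylchroman-2-yl]ethan-1-ol | OCC[C@]1(C)CCc2c(C)c(OCc3ccccc3)c(C)c(C)c2O1 | intermediate
13 | (2S)-6-(benzyloxy)-2-(2-bromoethyl)-2,5,7,8-tetramethylchromane | BrCC[C@]1(C)CCc2c(C)c(OCc3ccccc3)c(C)c(C)c2O1 | intermediate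
14 | (2S)-3-bromo-2-methylpropan-1-ol | OC[C@H](C)CBr | starting material
15 | [(2S)-3-bromo-2-methylpropoxy](tert-butyl)dimethylsilane | CC(C)(C)[Si](C)(C)OC[C@H](C)CBr | intermediate
16 | (6R)-8-bromo-2,6-dimethyloct-2-ene ((R)-citronellyl bromide) | BrCC[C@H](C)CCC=C(C)C | starting material
17 | {(2S)-3-[(tert-butyldimethylsilyl)oxy]-2-methylpropyl}magnesium bromide | CC(C)(C)[Si](C)(C)OC[C@H](C)C[Mg]Br | intermediate
18 | tert-butyl(dimethyl){[(2R,6S)-2,6,10-trimethylundec-9-en-1-yl]oxy}silane | CC(C)(C)[Si](C)(C)OC[C@H](C)CCC[C@H](C)CCC=C(C)C | intermediate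
19 | tert-butyl{[(2R,6S,9RS)-9-chloro-2,6,10-trimethylundec-10-en-1-yl]oxy}dimethylsilane (mixture of C9 epimers) | CC(C)(C)[Si](C)(C)OC[C@H](C)CCC[C@H](C)CCC(Cl)C(C)=C | intermediate
20 | tert-butyl(dimethyl){[(2R,6S)-2,6,10-trimethylundec-10-en-1-yl]oxy}silane | CC(C)(C)[Si](C)(C)OC[C@H](C)CCC[C@H](C)CCCC(C)=C | intermediate
21 | (2R,6S)-2,6,10-trimethylundec-10-en-1-ol | OC[C@H](C)CCC[C@H](C)CCCC(C)=C | intermediate
22 | (6S,10R)-11-bromo-2,6,10-trimethylundec-1-ene | BrC[C@H](C)CCC[C@H](C)CCCC(C)=C | intermediate
23 | [(2R,6S)-2,6,10-trimethylundec-10-en-1-yl]magnesium bromide | Br[Mg]C[C@H](C)CCC[C@H](C)CCCC(C)=C | intermediate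
24 | (2R)-6-(benzyloxy)-2,5,7,8-tetramethyl-2-[(4R,8S)-4,8,12-trimethyltridec-12-en-1-yl]chromane | C=C(C)CCC[C@@H](C)CCC[C@@H](C)CCC[C@]1(C)CCc2c(C)c(OCc3ccccc3)c(C)c(C)c2O1 | intermediate
25 | (2R)-2,5,7,8-tetramethyl-2-[(4R,8S)-4,8,12-trimethyltridec-12-en-1-yl]chroman-6-ol | C=C(C)CCC[C@@H](C)CCC[C@@H](C)CCC[C@]1(C)CCc2c(C)c(O)c(C)c(C)c2O1 | target

**Totals**

Total step count: 15.
Longest linear sequence: 9 steps (steps 1–7, 14, 15, from 1); the side-chain branch (steps 8–13) joins at step 14.

**Steps most likely to fail**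

Step 5. The bis(oxazoline) may be displaced from Pd(II) by CO, or a ligand-free background oxypalladation may compete, so that enantioface selectivity erodes; CO may also reduce Pd(II) to inactive Pd(0) faster than benzoquinone reoxidises it, so that the cycle stalls. The fallback sets out from 6 and comes back at 12, and replaces asymmetric catalysis by classical resolution. Horner–Wadsworth–Emmons olefination of 6 (trimethyl phosphonoacetate, NaH, THF, 0 °C → reflux) should give, through 7, methyl (2E/Z)-5-[5-(benzyloxy)-2-hydroxy-3,4,6-trimethylphenyl]-3-methylpent-2-enoate F1, whose phenoxide should close in the same flask by intramolecular oxa-Michael addition to rac-methyl 2-[6-(benzyloxy)-2,5,7,8-tetramethylchroman-2-yl]acetate F2. Saponification (NaOH, aq. MeOH) should give rac-2-[6-(benzyloxy)-2,5,7,8-tetramethylchroman-2-yl]acetic acid F3. Crystallisation with (S)-1-phenylethylamine should give the diastereomerically pure salt (1S)-1-phenylethanaminium 2-[(2S)-6-(benzyloxy)-2,5,7,8-tetramethylchroman-2-yl]acetate F4 (the (R)-amine is used if the salt of the wanted acid proves the more soluble one). Acidification should release 2-[(2S)-6-(benzyloxy)-2,5,7,8-tetramethylchroman-2-yl]acetic acid F5, and LiAlH4 in THF should reduce it to 12.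

Step 11. Hydride may be delivered to the unsubstituted terminus of the π-allyl palladium intermediate, or β-hydride elimination to a diene may compete, so that the trisubstituted alkene returns or over-unsaturated material forms instead of the isopropenyl terminus. The fallback sets out from 18 and comes back at 20, and builds the terminus by C–C coupling instead of transposition. Ozonolysis of 18 (O3, CH2Cl2, −78 °C; then PPh3) should give (4S,8R)-9-{[tert-butyl(dimethyl)silyl]oxy}-4,8-dimethylnonanal F6. NaBH4 in MeOH should reduce it to (4S,8R)-9-{[tert-butyl(dimethyl)silyl]oxy}-4,8-dimethylnonan-1-ol F7. I2, PPh3 and imidazole should convert this into tert-butyl{[(2R,6S)-9-iodo-2,6-dimethylnonyl]oxy}dimethylsilane F8. Copper-catalysed coupling with isopropenylmagnesium bromide (Li2CuCl4 cat., THF, −20 °C → rt) should then give 20.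

Step 14. Bromine–magnesium exchange between 23 and 13 followed by homocoupling, or base-induced elimination of HBr from 13 to a 2-vinylchroman, may outrun the copper-catalysed C(sp3)–C(sp3) bond formation. The fallback sets out from 13 and comes back at 25, and replaces the cross-coupling by sulfone alkylation. Displacement of bromide with sodium benzenesulfinate (DMF, 60 °C) should give (2S)-6-(benzyloxy)-2,5,7,8-tetramethyl-2-[2-(phenylsulfonyl)ethyl]chromane F9. Deprotonation with n-BuLi (THF, −78 °C) should give {2-[(2S)-6-(benzyloxy)-2,5,7,8-tetramethylchroman-2-yl]-1-(phenylsulfonyl)ethyl}lithium F10. Alkylation with bromide 22 (DMPU, −78 °C → rt) should give (2S)-6-(benzyloxy)-2,5,7,8-tetramethyl-2-[(2RS,4R,8S)-4,8,12-trimethyl-2-(phenylsulfonyl)tridec-12-en-1-yl]chromane F11. Sodium in liquid ammonia/THF at −78 °C should then remove the sulfonyl and benzyl groups in one operation to give 25.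

**Further compounds**

F1 | step 5 | methyl (2E/Z)-5-[5-(benzyloxy)-2-hydroxy-3,4,6-trimethylphenyl]-3-methylpent-2-enoate | COC(=O)C=C(C)CCc1c(C)c(OCc2ccccc2)c(C)c(C)c1O
F2 | step 5 | rac-methyl 2-[6-(benzyloxy)-2,5,7,8-tetramethylchroman-2-yl]acetate | COC(=O)CC1(C)CCc2c(C)c(OCc3ccccc3)c(C)c(C)c2O1
F3 | step 5 | rac-2-[6-(benzyloxy)-2,5,7,8-tetramethylchroman-2-yl]acetic acid | OC(=O)CC1(C)CCc2c(C)c(OCc3ccccc3)c(C)c(C)c2O1
F4 | step 5 | (1S)-1-phenylethanaminium 2-[(2S)-6-(benzyloxy)-2,5,7,8-tetramethylchroman-2-yl]acetate | [O-]C(=O)C[C@]1(C)CCc2c(C)c(OCc3ccccc3)c(C)c(C)c2O1.C[C@H]([NH3+])c1ccccc1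
F5 | step 5 | 2-[(2S)-6-(benzyloxy)-2,5,7,8-tetramethylchroman-2-yl]acetic acid | OC(=O)C[C@]1(C)CCc2c(C)c(OCc3ccccc3)c(C)c(C)c2O1
F6 | step 11 | (4S,8R)-9-{[tert-butyl(dimethyl)silyl]oxy}-4,8-dimethylnonanal | CC(C)(C)[Si](C)(C)OC[C@H](C)CCC[C@H](C)CCC=O
F7 | step 11 | (4S,8R)-9-{[tert-butyl(dimethyl)silyl]oxy}-4,8-dimethylnonan-1-ol | CC(C)(C)[Si](C)(C)OC[C@H](C)CCC[C@H](C)CCCO
F8 | step 11 | tert-butyl{[(2R,6S)-9-iodo-2,6-dimethylnonyl]oxy}dimethylsilane | CC(C)(C)[Si](C)(C)OC[C@H](C)CCC[C@H](C)CCCI
F9 | step 14 | (2S)-6-(benzyloxy)-2,5,7,8-tetramethyl-2-[2-(phenylsulfonyl)ethyl]chromane | O=S(=O)(CC[C@]1(C)CCc2c(C)c(OCc3ccccc3)c(C)c(C)c2O1)c1ccccc1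
F10 | step 14 | {2-[(2S)-6-(benzyloxy)-2,5,7,8-tetramethylchroman-2-yl]-1-(phenylsulfonyl)ethyl}lithium | [Li]C(C[C@]1(C)CCc2c(C)c(OCc3ccccc3)c(C)c(C)c2O1)S(=O)(=O)c1ccccc1
F11 | step 14 | (2S)-6-(benzyloxy)-2,5,7,8-tetramethyl-2-[(2RS,4R,8S)-4,8,12-trimethyl-2-(phenylsulfonyl)tridec-12-en-1-yl]chromane | C=C(C)CCC[C@@H](C)CCC[C@@H](C)CC(C[C@]1(C)CCc2c(C)c(OCc3ccccc3)c(C)c(C)c2O1)S(=O)(=O)c1ccccc1
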